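Numbering used below: ring atoms C1–C8a are those of the hexahydronaphthalene of the target (C1 carries the ester oxygen, C3 the ring methyl, C7 the tertiary alcohol, C8 the quaternary carbon, C9 is the ketone carbon on C8). The acyl chain is numbered C1' (free carboxyl) to C12' (ester carbonyl).

## Structural features

The core is a 1,2,3,7,8,8a-hexahydronaphthalene (ring A: C1, C2, C3, C4, C4a, C8a; ring B: C4a, C5, C6, C7, C8, C8a) whose conjugated diene C4=C4a–C5=C6 runs across both rings, so C8a is the only ring-fusion stereocentre. Ring B carries three contiguous stereocentres, C7 (tertiary alcohol with methyl), C8 (quaternary, methyl and 3-hydroxypropanoyl) and C8a (H); C8a is flanked on the other side by C1 (acyloxy), and C3 (methyl) stands alone in ring A. C1–O, C7–OH and C8–CH3 lie on one face; C3–CH3, C7–CH3, the C8 acyl group and C8a–H lie on the other (1S,3S,7R,8R,8aS). The C1 oxygen is acylated by a twelve-carbon chain: an anti α-methyl-β-hydroxy unit (C11' S, C10' R) attached to an all-E 5',9'-dimethyl tetraenoic acid. Fragile elements are the tertiary dienylic alcohol at C7 (ionises in acid), the C7–OH/C9=O tertiary aldol (retro-aldol opening of ring B in base), the primary β-hydroxy ketone (dehydration), the α-epimerisable β-hydroxy ester, and the tetraene acid (light, acid, oxygen). The real difficulty is the C8–C8a bond: it joins a quaternary carbon, itself next to the fully substituted C7, to C8a, with all three configurations fixed relative to C1, and the diene must sit at C4=C4a–C5=C6 without late oxidation. The key step exploits the array C9(=O)–C8–C8a–C4a=C4, which is a γ,δ-unsaturated carbonyl unit, the retron of a Claisen rearrangement of a ring A allylic ester at C4.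

## Logic of the disconnections

46 is cut at the C7'–C8' single bond in the middle of the tetraene, giving 41 and 45. The sensitive tetraene acid then appears only in the last step, and the free carboxyl group needs no protecting group. The forward step must be a cross-coupling that tolerates three hydroxyl groups and a carboxylic acid and keeps both alkene geometries.

41 is cut at the C1–O acyl bond (through 40) into 29 and 38. The decalin and the anti stereodiad are then made independently. The forward acylation must work on a hindered secondary alcohol without epimerising C11', and all silyl groups must leave under buffered fluoride.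

29 is traced through 28, 27 and 25 to 23 by cutting the two C–C bonds of the 3-hydroxypropanoyl group: the CH2–CH2OH bond (formaldehyde aldol) and the C9–CH3 bond (methyllithium on a carboxylic acid). C9 is thereby an acid, which is what the key step delivers, and because C8 is quaternary the ketone can enolise on one side only. The C7 oxygen must stay masked during enolate chemistry to block retro-aldol cleavage.

23 is cut at C5=C6 to give 22. This opens ring B to a ring A diene carrying a vinyl group on C7; the diene of the target arises at the correct oxidation level. The forward metathesis must close a six-membered ring next to two fully substituted carbons.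

22 is cut at the C8–C8a bond with re-formation of a C4–O bond and shift of the alkene from C4=C4a to C4a=C8a, giving 18 (key disconnection). The quaternary C8 becomes a trigonal enolate carbon and C8a an alkene carbon. Their configurations are traced back to the C4 carbinol and to the enolate geometry, and the molecule falls into a ring A alcohol and a five-carbon hydroxy acid. The forward step needs a single ketene acetal geometry, a chair transition state, and enolisation faster than retro-aldol cleavage.

18 is cut at the C4–O acyl bond into 9 and 16. The strained lactone serves as acyl donor, so the free tertiary hydroxyl needed for chelation is kept and no carboxyl activation is carried out next to it. The forward step needs attack at the acyl carbon only.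

16 is traced through 15, 13 and 12 to 10. The C7 carbinol is taken from the chiral pool; the vinyl group comes from the CH2–CH2–O arm by selenide opening and elimination, and the α-methyl group by alkylation. No asymmetric synthesis of a tertiary alcohol is required, and the α-centre need not be controlled because it is planarised later.

9 is traced through 8, 7, 6, 4, 3 and 2 to 1 by cutting the C4a–vinyl bond (cross-coupling), the C4–H bond (carbonyl reduction), the C3–CH3 bond (enolate alkylation) and the C1–H bond (asymmetric reduction). All ring A stereocentres then derive from the one carbinol set in step 1. The alkylation must go trans to the C1 oxygen and the reduction trans to the new methyl group.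

38 is cut at C10'–C11' (through 37 and 36) into 33 and 34, and 33 is traced through 32 to 30. The anti stereodiad comes from one auxiliary-controlled aldol and the E-vinyl iodide from a syn carbometalation. The forward aldol must be anti-selective on a non-enolisable enal.

45 is cut at C2'=C3' (through 44) and at the C7'–Sn bond (through 43) to 42, which already contains the C4'=C5' E-alkene. The forward steps are an E-selective olefination and a syn hydrostannation placing tin on the terminal carbon.

## Other disconnections considered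

Alternative 1: This is the disconnection that comes to mind first. After cutting the C1 ester, ring B is cut at C4a–C8a and C7–C8, leading to the open-chain trienone A1 (E,E-diene at C4a–C7, E-enone at C8=C8a); the forward key step is an intramolecular Diels–Alder reaction giving the octahydronaphthalene A2. Its ground for rejection is structural: a diene terminus at C7 that carries only methyl delivers A2 with H at C7 and at C4a, so the tertiary C7 hydroxyl would have to be introduced later at an allylic C–H with retention, and C4=C4a by dehydrogenation into conjugation without moving C5=C6. These are two late redox operations on a molecule that already holds the retro-aldol-prone array. The facial course of the cycloaddition would also rest on the remote C1 and C3 centres. The chosen plan reaches the diene and the C7 oxygen at their final oxidation level and controls C8 and C8a from the adjacent C4 carbinol.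

Alternative 2: Both rings are cut at their alkenes (C4=C4a and C5=C6), leading to the open-chain dienyne A3 with an ethynyl group on C8a and vinyl groups on C3 and C7; the forward key step is a ruthenium-catalysed dienyne ring-closing metathesis cascade that would close rings A and B and lay down the diene in one operation. The step creates no stereocentre. All five, including the vicinal fully substituted C7 and C8 next to the propargylic C8a, would have to be set on a flexible chain, where no reliable method for that triad exists, so the real difficulty is moved rather than solved. The Claisen plan sets C8 and C8a under cyclic control and still closes ring B by a single metathesis.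

Alternative 3: Ring B is cut at the C7–C8 bond (retro-aldol), leading to the ring A diketone A4 with a (Z)-configured 3-oxobut-1-enyl group on C4a and a 1-methyl-2-oxoalkyl group on C8a; the forward key step is an intramolecular aldol addition of the C8 enolate to the methyl ketone. Mechanistic grounds speak against it. The (Z)-dienone of A4 is set up for oxa-6π electrocyclisation and Z to E isomerisation, the ketone can enolise on two sides, and an aldol that creates two vicinal fully substituted carbons is expected to lie on the side of the open form, which is the fragility of the target itself. The configurations at C7 and C8 would then depend on an equilibrium rather than on a defined transition state.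

Key step: step 13

Assumption: the α-carbon that becomes C8 is carried as a mixture of epimers in 12, 13, 15, 16 and 18, because it is converted into a trigonal enolate carbon in step 13; the SMILES of these compounds leave that centre undefined.

## Steps

Step 1
Reactants: 1 1,4-dioxaspiro[4.5]dec-6-en-8-one
Product: 2 (8S)-1,4-dioxaspiro[4.5]dec-6-en-8-ol
Conditions: RuCl[(S,S)-TsDPEN](p-cymene) (1 mol%), KOH (2 mol%), i-PrOH, 25 °C
Reagents that add atoms: none
Why: Noyori-type asymmetric transfer hydrogenation reduces the carbonyl 1,2-selectively through the metal hydride/N–H pair; with the (S,S)-ligand the enone alkene takes the place of the aryl group of an aryl ketone, which should give the (S)-carbinol that becomes C1.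

Step 2
Reactants: 2 (8S)-1,4-dioxaspiro[4.5]dec-6-en-8-ol
Product: 3 (4S)-4-hydroxycyclohex-2-en-1-one
Conditions: Amberlyst-15 (cat.), acetone/H2O (10:1), 25 °C
Reagents that add atoms: water, O
Why: Acid-catalysed ketal hydrolysis unmasks the enone that becomes C4/C4a/C8a; the mild solid acid should avoid allylic transposition, and the carbinol centre is not involved.

Step 3
Reactants: 3 (4S)-4-hydroxycyclohex-2-en-1-one
Product: 4 (4S)-4-(triethylsilyloxy)cyclohex-2-en-1-one
Conditions: Et3SiCl, imidazole, CH2Cl2, 0 °C
Reagents that add atoms: chlorotriethylsilane, CC[Si](Cl)(CC)CC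
Why: Standard silylation; the triethylsilyl ether survives the base and metal chemistry ahead and can later be cleaved in the presence of a primary tert-butyldimethylsilyl ether.

Step 4
Reactants: 4 (4S)-4-(triethylsilyloxy)cyclohex-2-en-1-one
Product: 6 (4S,6S)-6-methyl-4-(triethylsilyloxy)cyclohex-2-en-1-one, via lithium dienolate 5 (not isolated)
Conditions: LiN(i-Pr)2 (1.1 equiv), THF, −78 °C; MeI, −78 → −40 °C
Reagents that add atoms: iodomethane, CI
Why: Kinetic α'-deprotonation gives the cross-conjugated dienolate, and axial attack of iodomethane anti to the silyloxy group in the 1,3-position should give the trans isomer, which sets C3; the product is kept from equilibrating conditions because the cis isomer is expected to be the thermodynamic one.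

Step 5
Reactants: 6 (4S,6S)-6-methyl-4-(triethylsilyloxy)cyclohex-2-en-1-one
Product: 7 (4S,6S)-2-iodo-6-methyl-4-(triethylsilyloxy)cyclohex-2-en-1-one
Conditions: I2, pyridine/CH2Cl2 (1:1), 0 → 25 °C
Reagents that add atoms: iodine, II
Why: Amine-mediated α-iodination of an enone (conjugate addition of pyridine, iodination of the enolate, elimination) installs the handle at the future C4a; pyridine is too weak a base to epimerise C3.

Step 6
Reactants: 7 (4S,6S)-2-iodo-6-methyl-4-(triethylsilyloxy)cyclohex-2-en-1-one
Product: 8 (1R,4S,6S)-2-iodo-6-methyl-4-(triethylsilyloxy)cyclohex-2-en-1-ol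
Conditions: NaBH4, CeCl3·7H2O, MeOH, −78 → −40 °C
Reagents that add atoms: none
Why: Luche reduction is 1,2-selective; axial hydride attack on the half-chair with equatorial methyl should give the equatorial alcohol trans to the adjacent methyl and therefore cis to the C1 silyloxy group, which sets the C4 carbinol that later directs the Claisen step.

Step 7
Reactants: 8 (1R,4S,6S)-2-iodo-6-methyl-4-(triethylsilyloxy)cyclohex-2-en-1-ol
Product: 9 (1R,4S,6S)-2-ethenyl-6-methyl-4-(triethylsilyloxy)cyclohex-2-en-1-ol
Conditions: Bu3SnCH=CH2, Pd(PPh3)4 (5 mol%), CuI (10 mol%), DMF, 50 °C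
Reagents that add atoms: tributyl(vinyl)stannane, C=C[Sn](CCCC)(CCCC)CCCC
Why: Stille coupling of the alkenyl iodide proceeds with retention and tolerates the free allylic hydroxyl; the new vinyl group is the future C5 and makes the ring alkene the central part of the allyl unit of step 13.

Step 8
Reactants: 10 (R)-mevalonolactone [(4R)-4-hydroxy-4-methyloxan-2-one]
Product: 12 (4R)-4-hydroxy-3,4-dimethyloxan-2-one (both C3 epimers), via dilithium alkoxide enolate 11 (not isolated)
Conditions: LiN(i-Pr)2 (2.2 equiv), THF, −78 → −30 °C; MeI, DMPU, −78 → −40 °C; AcOH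
Reagents that add atoms: iodomethane, CI
Why: Fráter–Seebach-type alkylation of the β-hydroxy lactone dianion; the alkoxide cannot leave, so β-elimination is blocked, the C4 carbinol (future C7) is untouched, and the configuration of the new centre is of no consequence.

Step 9
Reactants: 12 (4R)-4-hydroxy-3,4-dimethyloxan-2-one (both C3 epimers)
Product: 13 (3R)-3-hydroxy-2,3-dimethyl-5-(phenylselanyl)pentanoic acid (both C2 epimers)
Conditions: PhSeH, NaH, DMF, 0 °C; then 12, 90 °C; 1 M HCl work-up
Reagents that add atoms: benzeneselenol, [SeH]c1ccccc1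
Why: The soft selenolate opens the lactone by SN2 attack at the O–CH2 carbon (alkyl–oxygen cleavage), giving the ω-selanyl carboxylate; the tertiary carbinol carbon is not involved.

Step 10
Reactants: 13 (3R)-3-hydroxy-2,3-dimethyl-5-(phenylselanyl)pentanoic acid (both C2 epimers)
Product: 15 (3R)-3-hydroxy-2,3-dimethylpent-4-enoic acid (both C2 epimers), via selenoxide 14 (not isolated)
Conditions: 30% H2O2, pyridine, CH2Cl2, 0 → 30 °C
Reagents that add atoms: none
Why: Selenide oxidation followed by syn elimination of the selenoxide; only the CH2 next to the carbinol carbon offers β-hydrogens, so the terminal vinyl group (future C6) is the only possible alkene, and pyridine keeps the medium from ionising the tertiary allylic alcohol.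

Step 11
Reactants: 15 (3R)-3-hydroxy-2,3-dimethylpent-4-enoic acid (both C2 epimers)
Product: 16 (4R)-4-ethenyl-3,4-dimethyloxetan-2-one (both C3 epimers)
Conditions: PhSO2Cl, pyridine, 0 °C
Reagents that add atoms: none
Why: β-Lactonisation by carboxyl activation: the mixed sulfonic anhydride is attacked at the acyl carbon by the tertiary hydroxyl, so no bond to the carbinol carbon is broken and its configuration is retained.

Step 12
Reactants: 9 (1R,4S,6S)-2-ethenyl-6-methyl-4-(triethylsilyloxy)cyclohex-2-en-1-ol; 16 (4R)-4-ethenyl-3,4-dimethyloxetan-2-one (both C3 epimers)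
Product: 18 (1R,4S,6S)-2-ethenyl-6-methyl-4-(triethylsilyloxy)cyclohex-2-en-1-yl (3R)-3-hydroxy-2,3-dimethylpent-4-enoate (both C2 epimers), via lithium alkoxide 17 (not isolated)
Conditions: LiN(SiMe3)2 (1.05 equiv), THF, −78 °C; then 16, −78 → −40 °C; AcOH, −78 °C
Reagents that add atoms: none
Why: Acyl transfer from a β-lactone: the hard alkoxide attacks the strained acyl carbon (attack at the ring C–O carbon is blocked because it is fully substituted), which acylates the hindered C4 hydroxyl and leaves the tertiary hydroxyl free; the cold acidic quench should forestall retro-aldol cleavage of the released tertiary alkoxide.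

Step 13
Reactants: 18 (1R,4S,6S)-2-ethenyl-6-methyl-4-(triethylsilyloxy)cyclohex-2-en-1-yl (3R)-3-hydroxy-2,3-dimethylpent-4-enoate (both C2 epimers)
Product: 22 (2R,3R)-2-[(1S,4S,6S)-2-ethenyl-4-methyl-6-(triethylsilyloxy)cyclohex-2-en-1-yl]-2,3-dimethyl-3-(trimethylsilyloxy)pent-4-enoic acid, via dilithium ester dianion 19 (not isolated), via bis(trimethylsilyl) ketene acetal 20 (not isolated), via trimethylsilyl ester 21 (not isolated)
Conditions: LiN(i-Pr)2 (2.5 equiv), THF, −78 °C; Me3SiCl, Et3N, −78 → 55 °C; pH 7 phosphate buffer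
Reagents that add atoms: chlorotrimethylsilane, C[Si](C)(C)Cl
Why: Dianionic Ireland–Claisen rearrangement: the base first forms the tertiary alkoxide and then removes the α-proton, and in dianion 19 lithium bridges the C7 alkoxide and the enolate oxygen, so C7 is syn to the enolate oxygen and the α-methyl group syn to the allylic oxygen, a geometry that silylation fixes in ketene acetal 20. On warming, 20 undergoes a concerted suprafacial [3,3] shift over the C4–C4a=C8a allyl unit: the C4–O bond breaks, the C8–C8a bond forms on the face that carried the oxygen, and the ring alkene moves to C4=C4a in conjugation with the vinyl group. The closest known reaction types are the rearrangement of dianions of allyl β-hydroxy esters and the Ireland–Claisen rearrangement of cyclohex-2-enyl esters to α-quaternary acids. The step closes no ring; it joins ring A to the C6–C9 chain, and ring B is closed in step 14. C8a is controlled by the C4 carbinol through 1,3-transfer of chirality, which places C8 cis to the C1 silyloxy group and leaves C8a–H on the opposite face. C8 is controlled by the ketene acetal geometry together with a chair transition state, in which the bulky C7 group is pseudo-equatorial and the methyl group pseudo-axial; the boat would push that methyl group over ring A next to C1 and eclipse the silyloxy group with the C4a vinyl substituent. C7 is carried in from 10 and is not touched. The step therefore needs a single enolate geometry (secured by chelation), chair over boat (secured by the C4a substituent and by the methyl group syn to the allylic oxygen), and enolisation faster than retro-aldol cleavage of the aldolate (low temperature, excess base).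

Step 14
Reactants: 22 (2R,3R)-2-[(1S,4S,6S)-2-ethenyl-4-methyl-6-(triethylsilyloxy)cyclohex-2-en-1-yl]-2,3-dimethyl-3-(trimethylsilyloxy)pent-4-enoic acid
Product: 23 (1R,2R,6S,8S,8aS)-1,2,6-trimethyl-8-(triethylsilyloxy)-2-(trimethylsilyloxy)-1,2,6,7,8,8a-hexahydronaphthalene-1-carboxylic acid
Conditions: second-generation Hoveyda–Grubbs catalyst [RuCl2(H2IMes)(=CH-C6H4-2-O-i-Pr)] (5 mol%), toluene, 60 °C
Reagents that add atoms: none
Why: Ring-closing metathesis: the catalyst should load on the unhindered terminal alkene of the diene and close onto the vinyl group on C7, forming the six-membered ring B and the C5=C6 bond so that the C4=C4a–C5=C6 diene is complete; no stereocentre is affected and the free acid is tolerated.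

Step 15
Reactants: 23 (1R,2R,6S,8S,8aS)-1,2,6-trimethyl-8-(triethylsilyloxy)-2-(trimethylsilyloxy)-1,2,6,7,8,8a-hexahydronaphthalene-1-carboxylic acid
Product: 25 1-[(1R,2R,6S,8S,8aS)-1,2,6-trimethyl-8-(triethylsilyloxy)-2-(trimethylsilyloxy)-1,2,6,7,8,8a-hexahydronaphthalen-1-yl]ethan-1-one, via dilithium geminal diolate 24 (not isolated)
Conditions: MeLi (4 equiv), Et2O, 0 → 25 °C; then added to AcOH/THF, −78 °C
Reagents that add atoms: methyllithium, [Li]C
Why: Addition of methyllithium to the lithium carboxylate stops at the geminal diolate, which gives the methyl ketone only on protonation; the inverse quench destroys excess reagent at the same time, and the silyl ethers are inert.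

Step 16
Reactants: 25 1-[(1R,2R,6S,8S,8aS)-1,2,6-trimethyl-8-(triethylsilyloxy)-2-(trimethylsilyloxy)-1,2,6,7,8,8a-hexahydronaphthalen-1-yl]ethan-1-one
Product: 27 3-hydroxy-1-[(1R,2R,6S,8S,8aS)-1,2,6-trimethyl-8-(triethylsilyloxy)-2-(trimethylsilyloxy)-1,2,6,7,8,8a-hexahydronaphthalen-1-yl]propan-1-one, via lithium enolate 26 (not isolated)
Conditions: LiN(i-Pr)2 (1.2 equiv), THF, −78 °C; CH2O (gas, from paraformaldehyde), −78 °C; AcOH
Reagents that add atoms: formaldehyde, C=O
Why: Aldol addition to formaldehyde: C8 is quaternary, so only the methyl group can enolise; the silyl ether on the C7 oxygen blocks retro-aldol opening of ring B, and the cold quench should limit dehydration of the new β-hydroxy ketone.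

Step 17
Reactants: 27 3-hydroxy-1-[(1R,2R,6S,8S,8aS)-1,2,6-trimethyl-8-(triethylsilyloxy)-2-(trimethylsilyloxy)-1,2,6,7,8,8a-hexahydronaphthalen-1-yl]propan-1-one
Product: 28 3-(tert-butyldimethylsilyloxy)-1-[(1R,2R,6S,8S,8aS)-1,2,6-trimethyl-8-(triethylsilyloxy)-2-(trimethylsilyloxy)-1,2,6,7,8,8a-hexahydronaphthalen-1-yl]propan-1-one
Conditions: t-BuMe2SiCl, imidazole, DMF, 0 °C
Reagents that add atoms: tert-butylchlorodimethylsilane, CC(C)(C)[Si](C)(C)Cl
Why: Silylation of the only free (primary) hydroxyl; a β-silyloxy ketone is much less prone to elimination than a β-acyloxy ketone.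

Step 18
Reactants: 28 3-(tert-butyldimethylsilyloxy)-1-[(1R,2R,6S,8S,8aS)-1,2,6-trimethyl-8-(triethylsilyloxy)-2-(trimethylsilyloxy)-1,2,6,7,8,8a-hexahydronaphthalen-1-yl]propan-1-one
Product: 29 3-(tert-butyldimethylsilyloxy)-1-[(1R,2R,6S,8S,8aS)-2,8-dihydroxy-1,2,6-trimethyl-1,2,6,7,8,8a-hexahydronaphthalen-1-yl]propan-1-one
Conditions: HF·pyridine, pyridine, THF, 0 °C
Reagents that add atoms: none
Why: Buffered fluoride should cleave the secondary triethylsilyl and the tertiary trimethylsilyl ether well before the primary tert-butyldimethylsilyl ether; the non-ionising medium protects the dienylic C7 alcohol.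

Step 19
Reactants: 30 prop-2-yn-1-ol
Product: 32 (2E)-3-iodo-2-methylprop-2-en-1-ol, via alkenylalane 31 (not isolated)
Conditions: AlMe3 (3 equiv), Cp2ZrCl2 (25 mol%), CH2Cl2, 0 → 25 °C; I2, THF, −30 °C
Reagents that add atoms: trimethylaluminium, C[Al](C)C; iodine, II
Why: Negishi zirconium-catalysed carboalumination adds methyl and aluminium syn across the alkyne with aluminium on the terminal carbon, and iodinolysis with retention gives the E-alkenyl iodide (future C8'=C9').

Step 20
Reactants: 32 (2E)-3-iodo-2-methylprop-2-en-1-ol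
Product: 33 (2E)-3-iodo-2-methylprop-2-enal
Conditions: MnO2, CH2Cl2, 25 °C
Reagents that add atoms: none
Why: Selective oxidation of an allylic alcohol on the manganese dioxide surface; alkene geometry and the C–I bond are unaffected.

Step 21
Reactants: 33 (2E)-3-iodo-2-methylprop-2-enal; 34 (4R)-4-benzyl-3-propanoyl-1,3-oxazolidin-2-one
Product: 36 (4R)-4-benzyl-3-[(2S,3R,4E)-3-hydroxy-5-iodo-2,4-dimethylpent-4-enoyl]-1,3-oxazolidin-2-one, via trimethylsilyl ether 35 (not isolated)
Conditions: MgCl2 (20 mol%), Et3N, Me3SiCl, EtOAc, 25 °C; then CF3CO2H (cat.), MeOH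
Reagents that add atoms: none
Why: Magnesium halide-catalysed anti-aldol reaction of an Evans N-acyloxazolidinone: the chelated (Z)-magnesium enolate should react through a boat transition state on the face opposite the benzyl group (the face used in enolate alkylations), so the (R)-auxiliary should give the (2S,3R) anti adduct; silylation of the aldolate turns the catalyst over and the non-enolisable enal is the preferred type of substrate.

Step 22
Reactants: 36 (4R)-4-benzyl-3-[(2S,3R,4E)-3-hydroxy-5-iodo-2,4-dimethylpent-4-enoyl]-1,3-oxazolidin-2-one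
Product: 37 (4R)-4-benzyl-3-[(2S,3R,4E)-5-iodo-2,4-dimethyl-3-(triethylsilyloxy)pent-4-enoyl]-1,3-oxazolidin-2-one
Conditions: Et3SiOTf, 2,6-lutidine, CH2Cl2, −78 → 0 °C
Reagents that add atoms: triethylsilyl trifluoromethanesulfonate, CC[Si](CC)(CC)OS(=O)(=O)C(F)(F)F
Why: Silylation of the secondary allylic alcohol under non-nucleophilic base; it prevents self-acylation in step 24 and retro-aldol cleavage in step 23.

Step 23
Reactants: 37 (4R)-4-benzyl-3-[(2S,3R,4E)-5-iodo-2,4-dimethyl-3-(triethylsilyloxy)pent-4-enoyl]-1,3-oxazolidin-2-one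
Product: 38 (2S,3R,4E)-5-iodo-2,4-dimethyl-3-(triethylsilyloxy)pent-4-enoic acid
Conditions: LiOH, H2O2, THF/H2O (3:1), 0 °C; Na2SO3; HCl to pH 3
Reagents that add atoms: hydrogen peroxide (as lithium hydroperoxide), OO
Why: Hydroperoxide attacks the exocyclic imide carbonyl selectively and is too weakly basic to epimerise the α-centre; sulfite reduces the peracid to the acid and the auxiliary is recovered.

Step 24
Reactants: 29 3-(tert-butyldimethylsilyloxy)-1-[(1R,2R,6S,8S,8aS)-2,8-dihydroxy-1,2,6-trimethyl-1,2,6,7,8,8a-hexahydronaphthalen-1-yl]propan-1-one; 38 (2S,3R,4E)-5-iodo-2,4-dimethyl-3-(triethylsilyloxy)pent-4-enoic acid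
Product: 40 (1S,3S,7R,8R,8aS)-8-[3-(tert-butyldimethylsilyloxy)propanoyl]-7-hydroxy-3,7,8-trimethyl-1,2,3,7,8,8a-hexahydronaphthalen-1-yl (2S,3R,4E)-5-iodo-2,4-dimethyl-3-(triethylsilyloxy)pent-4-enoate, via mixed anhydride 39 (not isolated)
Conditions: 2,4,6-Cl3C6H2COCl, Et3N, toluene, 25 °C; then 29, DMAP, 25 → 40 °C
Reagents that add atoms: none
Why: Yamaguchi esterification: the acylpyridinium formed from the mixed anhydride acylates the secondary C1 hydroxyl, while the tertiary C7 hydroxyl is too hindered to compete; the amine bases are too weak to open the tertiary aldol.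

Step 25
Reactants: 40 (1S,3S,7R,8R,8aS)-8-[3-(tert-butyldimethylsilyloxy)propanoyl]-7-hydroxy-3,7,8-trimethyl-1,2,3,7,8,8a-hexahydronaphthalen-1-yl (2S,3R,4E)-5-iodo-2,4-dimethyl-3-(triethylsilyloxy)pent-4-enoate
Product: 41 (1S,3S,7R,8R,8aS)-7-hydroxy-8-(3-hydroxypropanoyl)-3,7,8-trimethyl-1,2,3,7,8,8a-hexahydronaphthalen-1-yl (2S,3R,4E)-3-hydroxy-5-iodo-2,4-dimethylpent-4-enoate
Conditions: HF·pyridine, pyridine, THF, 0 → 25 °C
Reagents that add atoms: none
Why: Buffered fluoride removes both remaining silyl ethers under conditions that are neither basic enough for retro-aldol or elimination nor acidic enough to ionise the C7 alcohol.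

Step 26
Reactants: 42 (2E)-3-methylpent-2-en-4-yn-1-ol
Product: 43 (2E,4E)-3-methyl-5-(tributylstannyl)penta-2,4-dien-1-ol
Conditions: Bu3SnH, PdCl2(PPh3)2 (2 mol%), THF, 0 °C
Reagents that add atoms: tributyltin hydride, CCCC[SnH](CCCC)CCCC
Why: Palladium-catalysed hydrostannation adds H and Sn syn across the terminal alkyne with tin on the less hindered terminal carbon, giving the E-dienylstannane (future C6'=C7'); a minor internal regioisomer would be removed by chromatography.

Step 27
Reactants: 43 (2E,4E)-3-methyl-5-(tributylstannyl)penta-2,4-dien-1-ol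
Product: 44 (2E,4E)-3-methyl-5-(tributylstannyl)penta-2,4-dienal
Conditions: MnO2, CH2Cl2, 25 °C
Reagents that add atoms: none
Why: Neutral allylic oxidation that leaves the acid-sensitive alkenylstannane intact.

Step 28
Reactants: 44 (2E,4E)-3-methyl-5-(tributylstannyl)penta-2,4-dienal
Product: 45 (2E,4E,6E)-5-methyl-7-(tributylstannyl)hepta-2,4,6-trienoic acid
Conditions: (EtO)2P(O)CH2CO2H, LiN(SiMe3)2 (2.1 equiv), THF, −78 → 0 °C; then 44, 0 → 25 °C; AcOH to pH 5
Reagents that add atoms: diethylphosphonoacetic acid, CCOP(=O)(CC(O)=O)OCC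
Why: Horner–Wadsworth–Emmons olefination with the dianion of the phosphonoacetic acid gives the E-configured acid directly, so no ester hydrolysis is needed; the weakly acidic work-up avoids protodestannylation.

Step 29
Reactants: 41 (1S,3S,7R,8R,8aS)-7-hydroxy-8-(3-hydroxypropanoyl)-3,7,8-trimethyl-1,2,3,7,8,8a-hexahydronaphthalen-1-yl (2S,3R,4E)-3-hydroxy-5-iodo-2,4-dimethylpent-4-enoate; 45 (2E,4E,6E)-5-methyl-7-(tributylstannyl)hepta-2,4,6-trienoic acid
Product: 46 calbistrin C
Conditions: Pd2(dba)3 (5 mol%), AsPh3 (20 mol%), i-Pr2NEt, DMF, 25 °C, dark; pH 5 buffer work-up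
Reagents that add atoms: none
Why: Stille coupling of an alkenyl iodide with an alkenylstannane proceeds with retention at both partners under neutral conditions and tolerates hydroxyl and carboxylate groups; forming the C7'–C8' bond last keeps handling of the tetraene to a minimum.

## Compound list

1 | 1,4-dioxaspiro[4.5]dec-6-en-8-one | O=C1C=CC2(CC1)OCCO2 | starting material
2 | (8S)-1,4-dioxaspiro[4.5]dec-6-en-8-ol | O[C@H]1CCC2(OCCO2)C=C1 | intermediate
3 | (4S)-4-hydroxycyclohex-2-en-1-one | O[C@H]1CCC(=O)C=C1 | intermediate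
4 | (4S)-4-(triethylsilyloxy)cyclohex-2-en-1-one | CC[Si](CC)(CC)O[C@H]1CCC(=O)C=C1 | intermediate
5 | lithium dienolate of 4 (O–Li at the former carbonyl, C=C towards the future C3) | CC[Si](CC)(CC)O[C@H]1CC=C(O[Li])C=C1 | intermediate
6 | (4S,6S)-6-methyl-4-(triethylsilyloxy)cyclohex-2-en-1-one | CC[Si](CC)(CC)O[C@H]1C[C@H](C)C(=O)C=C1 | intermediate
7 | (4S,6S)-2-iodo-6-methyl-4-(triethylsilyloxy)cyclohex-2-en-1-one | CC[Si](CC)(CC)O[C@H]1C[C@H](C)C(=O)C(I)=C1 | intermediate
8 | (1R,4S,6S)-2-iodo-6-methyl-4-(triethylsilyloxy)cyclohex-2-en-1-ol | CC[Si](CC)(CC)O[C@H]1C[C@H](C)[C@@H](O)C(I)=C1 | intermediate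
9 | (1R,4S,6S)-2-ethenyl-6-methyl-4-(triethylsilyloxy)cyclohex-2-en-1-ol | CC[Si](CC)(CC)O[C@H]1C[C@H](C)[C@@H](O)C(C=C)=C1 | intermediate
10 | (R)-mevalonolactone, (4R)-4-hydroxy-4-methyloxan-2-one | C[C@@]1(O)CCOC(=O)C1 | starting material
11 | dilithium alkoxide enolate of 10 | C[C@@]1(O[Li])CCOC(O[Li])=C1 | intermediate
12 | (4R)-4-hydroxy-3,4-dimethyloxan-2-one (both C3 epimers) | C[C@@]1(O)CCOC(=O)C1C | intermediate
13 | (3R)-3-hydroxy-2,3-dimethyl-5-(phenylselanyl)pentanoic acid (both C2 epimers) | OC(=O)C(C)[C@](C)(O)CC[Se]c1ccccc1 | intermediate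
14 | selenoxide of 13 | OC(=O)C(C)[C@](C)(O)CC[Se](=O)c1ccccc1 | intermediate
15 | (3R)-3-hydroxy-2,3-dimethylpent-4-enoic acid (both C2 epimers) | OC(=O)C(C)[C@](C)(O)C=C | intermediate
16 | (4R)-4-ethenyl-3,4-dimethyloxetan-2-one (both C3 epimers) | C=C[C@@]1(C)OC(=O)C1C | intermediate
17 | lithium alkoxide of 9 | CC[Si](CC)(CC)O[C@H]1C[C@H](C)[C@@H](O[Li])C(C=C)=C1 | intermediate
18 | (1R,4S,6S)-2-ethenyl-6-methyl-4-(triethylsilyloxy)cyclohex-2-en-1-yl (3R)-3-hydroxy-2,3-dimethylpent-4-enoate (both C2 epimers) | CC[Si](CC)(CC)O[C@H]1C[C@H](C)[C@@H](OC(=O)C(C)[C@](C)(O)C=C)C(C=C)=C1 | intermediate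
19 | dilithium dianion of 18 (C7 alkoxide and ester enolate, C7 syn to the enolate oxygen) | CC[Si](CC)(CC)O[C@H]1C[C@H](C)[C@@H](O/C(O[Li])=C(\C)[C@](C)(O[Li])C=C)C(C=C)=C1 | intermediate
20 | bis(trimethylsilyl) derivative of 19: silyl ketene acetal with C7 syn to OSiMe3, and C7 trimethylsilyl ether | CC[Si](CC)(CC)O[C@H]1C[C@H](C)[C@@H](O/C(O[Si](C)(C)C)=C(\C)[C@](C)(O[Si](C)(C)C)C=C)C(C=C)=C1 | intermediate
21 | trimethylsilyl ester of 22 | CC[Si](CC)(CC)O[C@H]1C[C@H](C)C=C(C=C)[C@H]1[C@@](C)(C(=O)O[Si](C)(C)C)[C@](C)(O[Si](C)(C)C)C=C | intermediate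
22 | (2R,3R)-2-[(1S,4S,6S)-2-ethenyl-4-methyl-6-(triethylsilyloxy)cyclohex-2-en-1-yl]-2,3-dimethyl-3-(trimethylsilyloxy)pent-4-enoic acid | CC[Si](CC)(CC)O[C@H]1C[C@H](C)C=C(C=C)[C@H]1[C@@](C)(C(O)=O)[C@](C)(O[Si](C)(C)C)C=C | intermediate
23 | (1R,2R,6S,8S,8aS)-1,2,6-trimethyl-8-(triethylsilyloxy)-2-(trimethylsilyloxy)-1,2,6,7,8,8a-hexahydronaphthalene-1-carboxylic acid | CC[Si](CC)(CC)O[C@H]1C[C@H](C)C=C2C=C[C@@](C)(O[Si](C)(C)C)[C@](C)(C(O)=O)[C@H]21 | intermediate
24 | dilithium geminal diolate from 23 and methyllithium | CC[Si](CC)(CC)O[C@H]1C[C@H](C)C=C2C=C[C@@](C)(O[Si](C)(C)C)[C@](C)(C(C)(O[Li])O[Li])[C@H]21 | intermediate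
25 | 1-[(1R,2R,6S,8S,8aS)-1,2,6-trimethyl-8-(triethylsilyloxy)-2-(trimethylsilyloxy)-1,2,6,7,8,8a-hexahydronaphthalen-1-yl]ethan-1-one | CC[Si](CC)(CC)O[C@H]1C[C@H](C)C=C2C=C[C@@](C)(O[Si](C)(C)C)[C@](C)(C(C)=O)[C@H]21 | intermediate
26 | lithium enolate of 25 | CC[Si](CC)(CC)O[C@H]1C[C@H](C)C=C2C=C[C@@](C)(O[Si](C)(C)C)[C@](C)(C(=C)O[Li])[C@H]21 | intermediate
27 | 3-hydroxy-1-[(1R,2R,6S,8S,8aS)-1,2,6-trimethyl-8-(triethylsilyloxy)-2-(trimethylsilyloxy)-1,2,6,7,8,8a-hexahydronaphthalen-1-yl]propan-1-one | CC[Si](CC)(CC)O[C@H]1C[C@H](C)C=C2C=C[C@@](C)(O[Si](C)(C)C)[C@](C)(C(=O)CCO)[C@H]21 | intermediate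
28 | 3-(tert-butyldimethylsilyloxy)-1-[(1R,2R,6S,8S,8aS)-1,2,6-trimethyl-8-(triethylsilyloxy)-2-(trimethylsilyloxy)-1,2,6,7,8,8a-hexahydronaphthalen-1-yl]propan-1-one | CC[Si](CC)(CC)O[C@H]1C[C@H](C)C=C2C=C[C@@](C)(O[Si](C)(C)C)[C@](C)(C(=O)CCO[Si](C)(C)C(C)(C)C)[C@H]21 | intermediate
29 | 3-(tert-butyldimethylsilyloxy)-1-[(1R,2R,6S,8S,8aS)-2,8-dihydroxy-1,2,6-trimethyl-1,2,6,7,8,8a-hexahydronaphthalen-1-yl]propan-1-one | O[C@H]1C[C@H](C)C=C2C=C[C@@](C)(O)[C@](C)(C(=O)CCO[Si](C)(C)C(C)(C)C)[C@H]21 | intermediate
30 | prop-2-yn-1-ol | OCC#C | starting material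
31 | alkenylalane from syn carboalumination of 30 (O–AlMe2 and C–AlMe2) | C[Al](C)/C=C(\C)CO[Al](C)C | intermediate
32 | (2E)-3-iodo-2-methylprop-2-en-1-ol | OC/C(C)=C/I | intermediate
33 | (2E)-3-iodo-2-methylprop-2-enal | O=C/C(C)=C/I | intermediate
34 | (4R)-4-benzyl-3-propanoyl-1,3-oxazolidin-2-one | CCC(=O)N1C(=O)OC[C@H]1Cc1ccccc1 | starting material
35 | trimethylsilyl ether of 36 | I/C=C(\C)[C@H](O[Si](C)(C)C)[C@H](C)C(=O)N1C(=O)OC[C@H]1Cc1ccccc1 | intermediate
36 | (4R)-4-benzyl-3-[(2S,3R,4E)-3-hydroxy-5-iodo-2,4-dimethylpent-4-enoyl]-1,3-oxazolidin-2-one | I/C=C(\C)[C@H](O)[C@H](C)C(=O)N1C(=O)OC[C@H]1Cc1ccccc1 | intermediate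
37 | (4R)-4-benzyl-3-[(2S,3R,4E)-5-iodo-2,4-dimethyl-3-(triethylsilyloxy)pent-4-enoyl]-1,3-oxazolidin-2-one | I/C=C(\C)[C@H](O[Si](CC)(CC)CC)[C@H](C)C(=O)N1C(=O)OC[C@H]1Cc1ccccc1 | intermediate
38 | (2S,3R,4E)-5-iodo-2,4-dimethyl-3-(triethylsilyloxy)pent-4-enoic acid | I/C=C(\C)[C@H](O[Si](CC)(CC)CC)[C@H](C)C(O)=O | intermediate
39 | mixed anhydride of 38 with 2,4,6-trichlorobenzoic acid | I/C=C(\C)[C@H](O[Si](CC)(CC)CC)[C@H](C)C(=O)OC(=O)c1c(Cl)cc(Cl)cc1Cl | intermediate
40 | (1S,3S,7R,8R,8aS)-8-[3-(tert-butyldimethylsilyloxy)propanoyl]-7-hydroxy-3,7,8-trimethyl-1,2,3,7,8,8a-hexahydronaphthalen-1-yl (2S,3R,4E)-5-iodo-2,4-dimethyl-3-(triethylsilyloxy)pent-4-enoate | I/C=C(\C)[C@H](O[Si](CC)(CC)CC)[C@H](C)C(=O)O[C@H]1C[C@H](C)C=C2C=C[C@@](C)(O)[C@](C)(C(=O)CCO[Si](C)(C)C(C)(C)C)[C@H]21 | intermediate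
41 | (1S,3S,7R,8R,8aS)-7-hydroxy-8-(3-hydroxypropanoyl)-3,7,8-trimethyl-1,2,3,7,8,8a-hexahydronaphthalen-1-yl (2S,3R,4E)-3-hydroxy-5-iodo-2,4-dimethylpent-4-enoate | I/C=C(\C)[C@H](O)[C@H](C)C(=O)O[C@H]1C[C@H](C)C=C2C=C[C@@](C)(O)[C@](C)(C(=O)CCO)[C@H]21 | intermediate
42 | (2E)-3-methylpent-2-en-4-yn-1-ol | C#C/C(C)=C/CO | starting material
43 | (2E,4E)-3-methyl-5-(tributylstannyl)penta-2,4-dien-1-ol | CCCC[Sn](CCCC)(CCCC)/C=C/C(C)=C/CO | intermediate
44 | (2E,4E)-3-methyl-5-(tributylstannyl)penta-2,4-dienal | CCCC[Sn](CCCC)(CCCC)/C=C/C(C)=C/C=O | intermediate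
45 | (2E,4E,6E)-5-methyl-7-(tributylstannyl)hepta-2,4,6-trienoic acid | CCCC[Sn](CCCC)(CCCC)/C=C/C(C)=C/C=C/C(O)=O | intermediate
46 | calbistrin C, (2E,4E,6E,8E,10R,11S)-10-hydroxy-12-{[(1S,3S,7R,8R,8aS)-7-hydroxy-8-(3-hydroxypropanoyl)-3,7,8-trimethyl-1,2,3,7,8,8a-hexahydronaphthalen-1-yl]oxy}-5,9,11-trimethyl-12-oxododeca-2,4,6,8-tetraenoic acid | CC(/C=C/C=C(\C)[C@H](O)[C@H](C)C(=O)O[C@H]1C[C@H](C)C=C2C=C[C@@](C)(O)[C@](C)(C(=O)CCO)[C@H]21)=C\C=C\C(=O)O | target

## Step count and least certain steps

Total step count: 29. Longest linear sequence: 17 steps (steps 1–7, 12–18, 24, 25, 29).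

Step 13 (key step). The most likely failure is retro-aldol fragmentation of the tertiary lithium aldolate before the hindered α-proton is removed, which would destroy the C7 centre; the second is partial passage through the boat transition state, which would erode the configuration at C8. The fallback makes the C7–vinyl bond after the sigmatropic step. It sets out from 9: transesterification with ethyl 2-methylacetoacetate (DMAP cat., toluene, reflux) would give the 2-methyl-3-oxobutanoate of 9, F1. Carroll rearrangement of its dianion (LiN(i-Pr)2, THF, −78 → 25 °C), whose enolate geometry is locked by chelation between the two oxygens and in which no aldolate is present, followed by in situ alkylation with allyl bromide, would give the allyl β-keto ester F2 with C8 and C8a in place. Cram-chelate addition of CH2=CHMgBr to the methyl ketone, from the side of the C8 methyl group and away from ring A, would give the tertiary allylic alcohol F3. Silylation (Me3SiOTf, 2,6-lutidine) would give the silyl ether F4, and deallylation with Pd(PPh3)4 and morpholine would return to the route at 22.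

Step 12. The most likely failure is ionisation and decarboxylation of the tertiary allylic β-lactone, or proton transfer from its α-position to the alkoxide instead of acyl transfer. The fallback avoids the lactone and sets out from 15: silylation of the tertiary hydroxyl (Me3SiOTf, 2,6-lutidine, then aqueous hydrolysis of the silyl ester) would give (3R)-2,3-dimethyl-3-(trimethylsilyloxy)pent-4-enoic acid, F5. Yamaguchi esterification of F5 with 9 would give the silylated ester F6, and K2CO3 in methanol at 0 °C would free the tertiary hydroxyl and return to the route at 18.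

Step 24. The most likely failure is slow acylation of the C1 hydroxyl, which is crowded by the quaternary C8, so that epimerisation at C11' or β-elimination in the activated acid competes. The fallback forms the ester bond with a small acyl group and makes the C10'–C11' bond afterwards. It sets out from 29: acryloyl chloride and i-Pr2NEt would give the acrylate F7. A rhodium-catalysed reductive anti-aldol reaction of F7 with 33 (Rh(Phebox-ip)(OAc)2(H2O), (EtO)2MeSiH, then hydrolytic work-up), with the catalyst antipode chosen for the (2S,3R) sense, would give the β-hydroxy ester F8. HF·pyridine would then remove the primary silyl ether and return to the route at 41.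

Step 15. The most likely failure is incomplete addition of methyllithium to the very hindered carboxylate. The fallback sets out from 23: 1-chloro-N,N,2-trimethylprop-1-en-1-amine would give the acid chloride F9 under neutral conditions, and Me2CuLi at −78 °C would convert F9 into the methyl ketone, returning to the route at 25.

Step 16. The most likely failure is a second hydroxymethylation or dehydration of the aldol during quench. The fallback sets out from 23: CH2=CHLi (2.2 equiv) would give the vinyl ketone F10. Copper-catalysed conjugate borylation (CuCl, NaOt-Bu, B2pin2, MeOH) would give the β-boryl ketone F11, and oxidation with NaBO3·4H2O would return to the route at 27.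

## Further compounds

F1 | step 13 | (1R,4S,6S)-2-ethenyl-6-methyl-4-(triethylsilyloxy)cyclohex-2-en-1-yl 2-methyl-3-oxobutanoate | CC[Si](CC)(CC)O[C@H]1C[C@H](C)[C@@H](OC(=O)C(C)C(C)=O)C(C=C)=C1
F2 | step 13 | prop-2-en-1-yl (2R)-2-[(1S,4S,6S)-2-ethenyl-4-methyl-6-(triethylsilyloxy)cyclohex-2-en-1-yl]-2-methyl-3-oxobutanoate | CC[Si](CC)(CC)O[C@H]1C[C@H](C)C=C(C=C)[C@H]1[C@@](C)(C(=O)OCC=C)C(C)=O
F3 | step 13 | prop-2-en-1-yl (2R,3R)-2-[(1S,4S,6S)-2-ethenyl-4-methyl-6-(triethylsilyloxy)cyclohex-2-en-1-yl]-3-hydroxy-2,3-dimethylpent-4-enoate | CC[Si](CC)(CC)O[C@H]1C[C@H](C)C=C(C=C)[C@H]1[C@@](C)(C(=O)OCC=C)[C@](C)(O)C=C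
F4 | step 13 | prop-2-en-1-yl (2R,3R)-2-[(1S,4S,6S)-2-ethenyl-4-methyl-6-(triethylsilyloxy)cyclohex-2-en-1-yl]-2,3-dimethyl-3-(trimethylsilyloxy)pent-4-enoate | CC[Si](CC)(CC)O[C@H]1C[C@H](C)C=C(C=C)[C@H]1[C@@](C)(C(=O)OCC=C)[C@](C)(O[Si](C)(C)C)C=C
F5 | step 12 | (3R)-2,3-dimethyl-3-(trimethylsilyloxy)pent-4-enoic acid (both C2 epimers) | C=C[C@@](C)(O[Si](C)(C)C)C(C)C(O)=O
F6 | step 12 | (1R,4S,6S)-2-ethenyl-6-methyl-4-(triethylsilyloxy)cyclohex-2-en-1-yl (3R)-2,3-dimethyl-3-(trimethylsilyloxy)pent-4-enoate (both C2 epimers) | CC[Si](CC)(CC)O[C@H]1C[C@H](C)[C@@H](OC(=O)C(C)[C@](C)(O[Si](C)(C)C)C=C)C(C=C)=C1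
F7 | step 24 | (1S,3S,7R,8R,8aS)-8-[3-(tert-butyldimethylsilyloxy)propanoyl]-7-hydroxy-3,7,8-trimethyl-1,2,3,7,8,8a-hexahydronaphthalen-1-yl prop-2-enoate | C=CC(=O)O[C@H]1C[C@H](C)C=C2C=C[C@@](C)(O)[C@](C)(C(=O)CCO[Si](C)(C)C(C)(C)C)[C@H]21
F8 | step 24 | (1S,3S,7R,8R,8aS)-8-[3-(tert-butyldimethylsilyloxy)propanoyl]-7-hydroxy-3,7,8-trimethyl-1,2,3,7,8,8a-hexahydronaphthalen-1-yl (2S,3R,4E)-3-hydroxy-5-iodo-2,4-dimethylpent-4-enoate | I/C=C(\C)[C@H](O)[C@H](C)C(=O)O[C@H]1C[C@H](C)C=C2C=C[C@@](C)(O)[C@](C)(C(=O)CCO[Si](C)(C)C(C)(C)C)[C@H]21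
F9 | step 15 | (1R,2R,6S,8S,8aS)-1,2,6-trimethyl-8-(triethylsilyloxy)-2-(trimethylsilyloxy)-1,2,6,7,8,8a-hexahydronaphthalene-1-carbonyl chloride | CC[Si](CC)(CC)O[C@H]1C[C@H](C)C=C2C=C[C@@](C)(O[Si](C)(C)C)[C@](C)(C(Cl)=O)[C@H]21
F10 | step 16 | 1-[(1R,2R,6S,8S,8aS)-1,2,6-trimethyl-8-(triethylsilyloxy)-2-(trimethylsilyloxy)-1,2,6,7,8,8a-hexahydronaphthalen-1-yl]prop-2-en-1-one | CC[Si](CC)(CC)O[C@H]1C[C@H](C)C=C2C=C[C@@](C)(O[Si](C)(C)C)[C@](C)(C(=O)C=C)[C@H]21
F11 | step 16 | 3-(4,4,5,5-tetramethyl-1,3,2-dioxaborolan-2-yl)-1-[(1R,2R,6S,8S,8aS)-1,2,6-trimethyl-8-(triethylsilyloxy)-2-(trimethylsilyloxy)-1,2,6,7,8,8a-hexahydronaphthalen-1-yl]propan-1-one | CC[Si](CC)(CC)O[C@H]1C[C@H](C)C=C2C=C[C@@](C)(O[Si](C)(C)C)[C@](C)(C(=O)CCB3OC(C)(C)C(C)(C)O3)[C@H]21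
A1 | alternative 1 | (4E,6S,8R,10E,12E)-1,6-bis(tert-butyldimethylsilyloxy)-4,8-dimethyltetradeca-4,10,12-trien-3-one (open-chain trienone) | C/C=C/C=C/C[C@@H](C)C[C@H](O[Si](C)(C)C(C)(C)C)/C=C(\C)C(=O)CCO[Si](C)(C)C(C)(C)C
A2 | alternative 1 | trans-fused octahydronaphthalene cycloadduct with H at C7 and C4a (C5=C6 alkene only) | CC(C)(C)[Si](C)(C)O[C@H]1C[C@H](C)C[C@@H]2C=C[C@H](C)[C@](C)(C(=O)CCO[Si](C)(C)C(C)(C)C)[C@H]21
A3 | alternative 2 | open-chain dienyne: C3–C2–C1–C8a–C8–C7 chain of the target with ethynyl on C8a and vinyl groups on C3 and C7 (silyl-protected) | C=C[C@@H](C)C[C@H](O[Si](CC)(CC)CC)[C@@H](C#C)[C@@](C)(C(=O)CCO[Si](C)(C)C(C)(C)C)[C@](C)(O[Si](C)(C)C)C=C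
A4 | alternative 3 | ring A diketone with a (Z)-3-oxobut-1-enyl group on C4a and a 5-(tert-butyldimethylsilyloxy)-3-oxopentan-2-yl group on C8a | CC(=O)/C=C\C1=C[C@@H](C)C[C@H](O[Si](CC)(CC)CC)[C@@H]1C(C)C(=O)CCO[Si](C)(C)C(C)(C)C
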